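I decide to freeze one thing, the rate at which target is born, and then ask how old target gets.

    reagent + free catalyst → catalyst intermediate A (k1 = 1.3 /M/s)
    catalyst intermediate A → released group + catalyst intermediate B (k2 = 0.11 /s)
    starting material + catalyst intermediate B ⇌ catalyst intermediate C (K3 = 2.4 /M, k3 = 1.4 /M/s)
    catalyst intermediate C → free catalyst + target (k4 = 0.40 /s)
    target → over-reaction product (k5 = 0.016 /s)

| setting | summer | dawn | autumn | midnight |
|---|---|---|---|---|
| starting material | 0.31 M | 0.31 M (fed, over 0.500 min) | 0.31 M | 0.31 M |
| reagent | 0.930 M | 0.930 M | 0.930 M | 0.930 M |
| free catalyst | 31 mM | 31 mM | 31 mM | 31 mM |
| time | 1.0 min | 1.0 min |  | 1.0 min |
| remark | a closed flask charged with all of it at once and left for 1.0 min | all but starting material at the start; starting material goes in evenly over 0.500 min, the run ends at 1.0 min | a single well-mixed tank run continuously and read at steady state, 1.0 min in it on average | a tube with plug flow, the mixed feed as stated, residence time 1.0 min |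

- the set-up with the highest share of target in all that became target or over-reaction product, at the outlet or at the end ("none" if the first two lie within 2 percentage points) (summer / dawn / autumn / midnight / none)
- share of target in all that became target or over-reaction product, at the outlet or at the end, summer
- share of target in all that became target or over-reaction product, at the outlet or at the end, dawn
- share of target in all that became target or over-reaction product, at the outlet or at the end, autumn
- share of target in all that became target or over-reaction product, at the outlet or at the end, midnight

- the stated concentrations are those of everything mixed, before any reaction; amounts are the same in each set-up
- the feed brings no volume worth counting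
- run time (summer): 1.0 min

One catalyst turn is the sum of its waits, with the way back in step 3 counted, and it takes 18.1 s. Step 2 has the longest wait, 9.09 s, but that is half of the turn, and step 3 with its way back takes 5.66 s, so I name no single rate-limiting step. The catalyst would need 3.01 min to work through the whole charge of starting material, which is longer than the run. So I hold the birth rate steady.

Let d = 0.016 /s, the decay constant of target. If target is born evenly over a window w, then S = (1 − exp(−d·w))/(d·w). In a steady tank with mean time τ, the share is 1/(1 + d·τ).

- summer: w = 1.0 min, S = 64.3 %, the survival share, the part of all target born that is still target when the window closes
- midnight: the same row
- dawn: w = 0.750 min, S = 71.3 %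
- autumn: τ = 1.0 min, share 51.0 %

I read the rows in turn. Midnight copies summer, since a plug in the tube is a closed flask in motion. Dawn's window is my rough guess: the feed arrives 0.250 min late on average, so I shorten the window by that much. Its target is younger, and its share is higher than summer's by 7 percentage points, which is more than the margin. Autumn is lowest. My choice is dawn.

The forecast differs slightly from my rows for summer, midnight and dawn and matches my autumn row: it gives 65.5 % for summer, 65.5 % for midnight, 70 % for dawn and 51 % for autumn, picks dawn, and rests on the view that “target forms at a nearly steady rate”.

The flasks give 65.9 % for summer, 65.9 % for midnight, 68.8 % for dawn and 51.0 % for autumn, so dawn comes first.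

Summer reads 1.6 points above my 64.3 %. Target and over-reaction product together gained 13.2 % of the charge in summer's first half and 15.0 % in its second. I now leave the summer flask until 1.5 min. The window widens to that time, so S falls to 53.0 %. That flask reads 53.4 %, with 57 % of its starting material still unbound.

The numbers of this flask were drawn at random within sensible limits; what happens was integrated by code.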